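**Retrosynthetic overview**
- C14 carbinol from CBS reduction of the macrocyclic α-methylene ketone; the 14-membered carbocycle is closed last, at C1–C14, by intramolecular Nozaki–Hiyama–Kishi reaction of a 2-iodoalkene with an aldehyde.
- C10–C11 epoxide from Shi epoxidation of the E-trisubstituted alkene on the acyclic lactone.
- Key disconnection C7–C8: intermolecular indium-mediated carbonyl allylation of an α-hydroxy aldehyde (fragment A, C1–C7) with a (Z)-2-(bromomethyl)enoate (fragment B, C8–C14 plus the three lactone carbons), then lactonisation.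
- Fragment A from (S)-citronellal (proline α-aminoxylation sets C6); fragment B from pent-4-yn-1-ol (Negishi carboalumination/oxirane, vinylalumination, SN2′ bromination).
- Ring order: γ-lactone (step 16), oxirane (step 17), carbocycle (step 20).

Assumption: the carbocycle is numbered C1–C14 in the order of the target SMILES (C1 carries the exocyclic methylene, C14 the allylic hydroxyl); the target is then 5S,6R,7R,8S,10R,11R,14S, with a cis-fused lactone and a trans epoxide.
Assumption: commercial (S)-citronellal of high enantiomeric purity is used.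

**Fragment A**

Step 1
Reactants: 1 (3S)-3,7-dimethyloct-6-enal [(S)-citronellal]
Product: 3 (2R,3S)-3,7-dimethyl-2-[(phenylamino)oxy]oct-6-en-1-ol, via α-anilinooxy aldehyde 2 (not isolated)
Conditions: 1 (1.5 equiv), PhNO (1.0 equiv), L-proline (20 mol%), DMSO, rt; then NaBH4, EtOH, 0 °C
Reagents that add atoms: nitrosobenzene, O=Nc1ccccc1
Why: Proline-catalysed α-aminoxylation (enamine catalysis) puts oxygen on C2 (future C6) with the (2R) configuration set by L-proline next to the existing (3S) methyl centre (future C5), and immediate borohydride reduction prevents epimerisation of the α-oxy aldehyde.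

Step 2
Reactants: 3 (2R,3S)-3,7-dimethyl-2-[(phenylamino)oxy]oct-6-en-1-ol
Product: 4 (2R,3S)-3,7-dimethyloct-6-ene-1,2-diol
Conditions: Zn dust, AcOH/EtOH, rt
Reagents that add atoms: none
Why: Reductive N–O bond cleavage by zinc in acetic acid frees the secondary alcohol without touching the alkene or either stereocentre.

Step 3
Reactants: 4 (2R,3S)-3,7-dimethyloct-6-ene-1,2-diol
Product: 5 (2R,3S)-1,2-bis[(tert-butyldimethylsilyl)oxy]-3,7-dimethyloct-6-ene
Conditions: TBSOTf (2.5 equiv), 2,6-lutidine, CH2Cl2, 0 °C → rt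
Reagents that add atoms: tert-butyldimethylsilyl trifluoromethanesulfonate, CC(C)(C)[Si](C)(C)OS(=O)(=O)C(F)(F)F
Why: Silyl ether formation with the silyl triflate protects both hydroxyls, including the hindered secondary one.

Step 4
Reactants: 5 (2R,3S)-1,2-bis[(tert-butyldimethylsilyl)oxy]-3,7-dimethyloct-6-ene
Product: 7 (4S,5R)-5,6-bis[(tert-butyldimethylsilyl)oxy]-4-methylhexan-1-ol, via aldehyde 6 (not isolated)
Conditions: O3, CH2Cl2/MeOH, −78 °C; then NaBH4, −78 → 0 °C
Reagents that add atoms: ozone, [O-][O+]=O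
Why: Ozonolysis with reductive borohydride work-up cleaves the only C=C bond and gives the primary alcohol directly, the silyl ethers being inert.

Step 5
Reactants: 7 (4S,5R)-5,6-bis[(tert-butyldimethylsilyl)oxy]-4-methylhexan-1-ol
Product: 8 (2R,3S)-1,2-bis[(tert-butyldimethylsilyl)oxy]-6-iodo-3-methylhexane
Conditions: I2, PPh3, imidazole, CH2Cl2, 0 °C → rt
Reagents that add atoms: iodine, II
Why: Appel-type iodination converts the primary alcohol into the iodide by SN2 displacement of the oxyphosphonium group.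

Step 6
Reactants: 8 (2R,3S)-1,2-bis[(tert-butyldimethylsilyl)oxy]-6-iodo-3-methylhexane
Product: 9 (2R,3S)-1,2-bis[(tert-butyldimethylsilyl)oxy]-3-methyloct-7-yne
Conditions: LiC≡CH·H2NCH2CH2NH2 (2 equiv), DMSO, 0 °C → rt
Reagents that add atoms: lithium acetylide–ethylenediamine complex, [Li]C#C.NCCN
Why: SN2 alkylation of lithium acetylide by the unhindered primary iodide adds the two carbons that become C1 and its exocyclic methylene.

Step 7
Reactants: 9 (2R,3S)-1,2-bis[(tert-butyldimethylsilyl)oxy]-3-methyloct-7-yne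
Product: 11 (2R,3S)-1,2-bis[(tert-butyldimethylsilyl)oxy]-7-iodo-3-methyloct-7-ene, via alkenylborane 10 (not isolated)
Conditions: B-iodo-9-borabicyclo[3.3.1]nonane (1.2 equiv), pentane/CH2Cl2, −20 → 0 °C; then AcOH, 0 °C → rt
Reagents that add atoms: B-iodo-9-borabicyclo[3.3.1]nonane, IB1C2CCCC1CCC2
Why: Haloboration–protodeboronation adds B–I syn and Markovnikov across the terminal alkyne (iodine on the internal carbon) and acetic acid then cleaves the C–B bond to give the 2-iodo-1-alkene needed for the later ring closure.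

Step 8
Reactants: 11 (2R,3S)-1,2-bis[(tert-butyldimethylsilyl)oxy]-7-iodo-3-methyloct-7-ene
Product: 12 (2R,3S)-2-[(tert-butyldimethylsilyl)oxy]-7-iodo-3-methyloct-7-en-1-ol
Conditions: HF·pyridine, pyridine, THF, 0 °C
Reagents that add atoms: none
Why: Selective desilylation works because the primary silyl ether is cleaved by buffered HF·pyridine much faster than the hindered secondary one.

Step 9
Reactants: 12 (2R,3S)-2-[(tert-butyldimethylsilyl)oxy]-7-iodo-3-methyloct-7-en-1-ol
Product: 13 (2R,3S)-2-[(tert-butyldimethylsilyl)oxy]-7-iodo-3-methyloct-7-enal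
Conditions: Dess–Martin periodinane, CH2Cl2, 0 °C → rt
Reagents that add atoms: none
Why: Dess–Martin oxidation gives the α-silyloxy aldehyde under non-basic conditions, so the α-centre (future C6) does not epimerise.

Step 10
Reactants: 13 (2R,3S)-2-[(tert-butyldimethylsilyl)oxy]-7-iodo-3-methyloct-7-enal
Product: 14 (2R,3S)-2-hydroxy-7-iodo-3-methyloct-7-enal
Conditions: 48% aq. HF/MeCN (1:19), 0 °C → rt; NaHCO3 quench; crude product used at once
Reagents that add atoms: none
Why: Acidic fluoride desilylation unmasks the free α-hydroxy aldehyde that the chelation-controlled coupling needs, and it is used immediately because it dimerises on standing.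

**Fragment B**

Step 11
Reactants: 15 pent-4-yn-1-ol
Product: 16 1-methoxy-4-[(pent-4-yn-1-yloxy)methyl]benzene
Conditions: NaH (1.05 equiv), 4-methoxybenzyl chloride, Bu4NI (cat.), THF/DMF, 0 °C → rt
Reagents that add atoms: 4-methoxybenzyl chloride, COc1ccc(CCl)cc1
Why: Williamson etherification proceeds through the alkoxide (formed in preference to the acetylide) and installs a PMB group that is later removable oxidatively at neutral pH.

Step 12
Reactants: 16 1-methoxy-4-[(pent-4-yn-1-yloxy)methyl]benzene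
Product: 18 (3E)-7-[(4-methoxybenzyl)oxy]-4-methylhept-3-en-1-ol, via alkenyldimethylalane 17 (not isolated)
Conditions: Me3Al (2 equiv), Cp2ZrCl2 (0.2 equiv), CH2Cl2, 0 °C → rt; evaporate excess Me3Al; n-BuLi, hexane/THF, −78 → 0 °C; oxirane, −78 °C → rt; aq. potassium sodium tartrate
Reagents that add atoms: trimethylaluminium, C[Al](C)C; oxirane, C1CO1
Why: Negishi zirconium-catalysed carboalumination adds methyl and aluminium syn across the alkyne to fix the E-trisubstituted C10=C11 alkene, and the derived alkenylalanate opens oxirane with retention of geometry to give the homoallylic alcohol.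

Step 13
Reactants: 18 (3E)-7-[(4-methoxybenzyl)oxy]-4-methylhept-3-en-1-ol
Product: 19 (3E)-7-[(4-methoxybenzyl)oxy]-4-methylhept-3-enal
Conditions: Dess–Martin periodinane, NaHCO3, CH2Cl2, 0 °C; used crude
Reagents that add atoms: none
Why: Buffered Dess–Martin oxidation gives the β,γ-unsaturated aldehyde without acid or base that would move the double bond into conjugation.

Step 14
Reactants: 19 (3E)-7-[(4-methoxybenzyl)oxy]-4-methylhept-3-enal; 20 ethyl propiolate
Product: 22 ethyl (5E)-3-hydroxy-9-[(4-methoxybenzyl)oxy]-6-methyl-2-methylidenenon-5-enoate (racemic at C3), via α-aluminoacrylate 21 (not isolated)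
Conditions: i-Bu2AlH, N-methylmorpholine N-oxide, THF, 0 °C, then 20; then 19, 0 °C → rt
Reagents that add atoms: none
Why: Vinylalumination (the aluminium variant of the Morita–Baylis–Hillman reaction) hydroaluminates ethyl propiolate regioselectively to the α-alumino acrylate, which adds to the aldehyde without amine base so the skipped alkene does not isomerise, and the racemic carbinol centre is erased in the next step.

Step 15
Reactants: 22 ethyl (5E)-3-hydroxy-9-[(4-methoxybenzyl)oxy]-6-methyl-2-methylidenenon-5-enoate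
Product: 23 ethyl (2Z,5E)-2-(bromomethyl)-9-[(4-methoxybenzyl)oxy]-6-methylnona-2,5-dienoate
Conditions: N-bromosuccinimide, Me2S, CH2Cl2, 0 °C → rt
Reagents that add atoms: N-bromosuccinimide, O=C1CCC(=O)N1Br
Why: Corey–Kim-type activation of the Baylis–Hillman alcohol followed by SN2′ attack of bromide gives the thermodynamically favoured (Z)-2-(bromomethyl)enoate.

**Fragment union and endgame**

Step 16
Reactants: 14 (2R,3S)-2-hydroxy-7-iodo-3-methyloct-7-enal; 23 ethyl (2Z,5E)-2-(bromomethyl)-9-[(4-methoxybenzyl)oxy]-6-methylnona-2,5-dienoate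
Product: 26 (4S,5R)-5-[(1R,2S)-1-hydroxy-6-iodo-2-methylhept-6-en-1-yl]-4-{(2E)-6-[(4-methoxybenzyl)oxy]-3-methylhex-2-en-1-yl}-3-methylideneoxolan-2-one, via allylindium species 24 (not isolated), via hydroxy ester 25 (not isolated)
Conditions: In powder (2 equiv), THF/H2O (1:1), rt; then TsOH·H2O (cat.), CH2Cl2, rt
Reagents that add atoms: none
Why: In this indium-mediated Barbier-type carbonyl allylation followed by acid-catalysed lactonisation, the allylindium attacks C7 through its γ-carbon (C8) in a chair transition state where the Z-allyl geometry gives the 7,8-syn adduct (cis-lactone) and chelation of indium by the free C6 hydroxyl and the carbonyl oxygen gives the 6,7-syn diol, so C7 (R) and C8 (S) are set by the existing C6 centre.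

Step 17
Reactants: 26 (4S,5R)-5-[(1R,2S)-1-hydroxy-6-iodo-2-methylhept-6-en-1-yl]-4-{(2E)-6-[(4-methoxybenzyl)oxy]-3-methylhex-2-en-1-yl}-3-methylideneoxolan-2-one
Product: 27 (4S,5R)-5-[(1R,2S)-1-hydroxy-6-iodo-2-methylhept-6-en-1-yl]-4-{[(2R,3R)-3-{3-[(4-methoxybenzyl)oxy]propyl}-3-methyloxiran-2-yl]methyl}-3-methylideneoxolan-2-one
Conditions: 1,2:4,5-di-O-isopropylidene-β-D-erythro-2,3-hexodiulo-2,6-pyranose (D-fructose-derived Shi ketone, 3 equiv), KHSO5 (as 2KHSO5·KHSO4·K2SO4), NaHCO3, MeCN/aq. disodium ethylenediaminetetraacetate, 0 °C, pH ≈ 8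
Reagents that add atoms: potassium peroxymonosulfate, [K+].[O-]S(=O)(=O)OO
Why: In the Shi asymmetric epoxidation the chiral dioxirane attacks the electron-rich E-trisubstituted C10=C11 alkene through the spiro transition state to give the (10R,11R)-trans-epoxide under reagent control, while the α-methylene lactone and the iodoalkene are too electron-poor to react.

Step 18
Reactants: 27 (4S,5R)-5-[(1R,2S)-1-hydroxy-6-iodo-2-methylhept-6-en-1-yl]-4-{[(2R,3R)-3-{3-[(4-methoxybenzyl)oxy]propyl}-3-methyloxiran-2-yl]methyl}-3-methylideneoxolan-2-one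
Product: 28 (4S,5R)-5-[(1R,2S)-1-hydroxy-6-iodo-2-methylhept-6-en-1-yl]-4-{[(2R,3R)-3-(3-hydroxypropyl)-3-methyloxiran-2-yl]methyl}-3-methylideneoxolan-2-one
Conditions: DDQ (1.5 equiv), CH2Cl2/pH 7 phosphate buffer (10:1), 0 °C
Reagents that add atoms: none
Why: Oxidative PMB ether cleavage by DDQ (benzylic hydride abstraction, then hydrolysis) under neutral buffer frees the primary alcohol without the acid that would open the epoxide.

Step 19
Reactants: 28 (4S,5R)-5-[(1R,2S)-1-hydroxy-6-iodo-2-methylhept-6-en-1-yl]-4-{[(2R,3R)-3-(3-hydroxypropyl)-3-methyloxiran-2-yl]methyl}-3-methylideneoxolan-2-one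
Product: 29 (4S,5R)-5-[(1R,2S)-1-hydroxy-6-iodo-2-methylhept-6-en-1-yl]-3-methylidene-4-{[(2R,3R)-3-methyl-3-(3-oxopropyl)oxiran-2-yl]methyl}oxolan-2-one
Conditions: [Cu(MeCN)4]OTf (10 mol%), 2,2′-bipyridine (10 mol%), 2,2,6,6-tetramethylpiperidin-1-oxyl (10 mol%), N-methylimidazole (20 mol%), air, MeCN, rt
Reagents that add atoms: none
Why: Stahl aerobic copper/nitroxyl oxidation is selective for the primary alcohol over the hindered secondary C6 alcohol and is neutral, so the γ,δ-epoxy alcohol does not cyclise.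

Step 20
Reactants: 29 (4S,5R)-5-[(1R,2S)-1-hydroxy-6-iodo-2-methylhept-6-en-1-yl]-3-methylidene-4-{[(2R,3R)-3-methyl-3-(3-oxopropyl)oxiran-2-yl]methyl}oxolan-2-one
Product: 31 macrocyclic C14 carbinol (5S,6R,7R,8S,10R,11R; mixture of C14 epimers), via alkenylchromium dichloride 30 (not isolated)
Conditions: CrCl2 (10 equiv), NiCl2 (0.1 equiv), DMSO/THF (3:1), rt, 2 mM, syringe-pump addition of 29
Reagents that add atoms: none
Why: In this intramolecular Nozaki–Hiyama–Kishi reaction the nickel-catalysed alkenylchromium formed from the 2-iodoalkene adds to the tethered aldehyde at high dilution and closes the 14-membered ring at C1–C14 while tolerating lactone, epoxide and free hydroxyl, with the C14 configuration left uncontrolled and both epimers carried on.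

Step 21
Reactants: 31 macrocyclic C14 carbinol (C14 epimer mixture)
Product: 32 macrocyclic enone (5S,6R,7R,8S,10R,11R; C14 ketone conjugated with the C1 methylidene)
Conditions: MnO2 (activated, 20 equiv), CH2Cl2, rt
Reagents that add atoms: none
Why: Chemoselective MnO2 oxidation converts both epimers of the allylic C14 alcohol into one α-methylene ketone and leaves the non-allylic C6 alcohol untouched.

Step 22
Reactants: 32 macrocyclic enone
Product: 33 target CNP0124069.2 (5S,6R,7R,8S,10R,11R,14S)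
Conditions: (R)-1-methyl-3,3-diphenyltetrahydro-1H,3H-pyrrolo[1,2-c][1,3,2]oxazaborole [(R)-Me-CBS, 1 equiv], catecholborane (3 equiv), toluene/CH2Cl2, −78 °C
Reagents that add atoms: none
Why: In the Corey–Bakshi–Shibata reduction the (R)-oxazaborolidine–borane complex binds the ketone with the alkenyl (C1) side as the large group and delivers hydride to give the (14S) allylic alcohol under reagent control, and 1,2-reduction at −78 °C leaves lactone, epoxide and alkenes alone.

**Compound list**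
1 | (3S)-3,7-dimethyloct-6-enal [(S)-citronellal] | CC(C)=CCC[C@H](C)CC=O | starting material
2 | (2R,3S)-3,7-dimethyl-2-[(phenylamino)oxy]oct-6-enal | CC(C)=CCC[C@H](C)[C@@H](ONc1ccccc1)C=O | intermediate (not isolated)
3 | (2R,3S)-3,7-dimethyl-2-[(phenylamino)oxy]oct-6-en-1-ol | CC(C)=CCC[C@H](C)[C@@H](ONc1ccccc1)CO | intermediate
4 | (2R,3S)-3,7-dimethyloct-6-ene-1,2-diol | CC(C)=CCC[C@H](C)[C@@H](O)CO | intermediate
5 | (2R,3S)-1,2-bis[(tert-butyldimethylsilyl)oxy]-3,7-dimethyloct-6-ene | CC(C)=CCC[C@H](C)[C@@H](O[Si](C)(C)C(C)(C)C)CO[Si](C)(C)C(C)(C)C | intermediate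
6 | (4S,5R)-5,6-bis[(tert-butyldimethylsilyl)oxy]-4-methylhexanal | O=CCC[C@H](C)[C@@H](O[Si](C)(C)C(C)(C)C)CO[Si](C)(C)C(C)(C)C | intermediate (not isolated)
7 | (4S,5R)-5,6-bis[(tert-butyldimethylsilyl)oxy]-4-methylhexan-1-ol | OCCC[C@H](C)[C@@H](O[Si](C)(C)C(C)(C)C)CO[Si](C)(C)C(C)(C)C | intermediate
8 | (2R,3S)-1,2-bis[(tert-butyldimethylsilyl)oxy]-6-iodo-3-methylhexane | ICCC[C@H](C)[C@@H](O[Si](C)(C)C(C)(C)C)CO[Si](C)(C)C(C)(C)C | intermediate
9 | (2R,3S)-1,2-bis[(tert-butyldimethylsilyl)oxy]-3-methyloct-7-yne | C#CCCC[C@H](C)[C@@H](O[Si](C)(C)C(C)(C)C)CO[Si](C)(C)C(C)(C)C | intermediate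
10 | 9-{(1Z,6S,7R)-7,8-bis[(tert-butyldimethylsilyl)oxy]-2-iodo-6-methyloct-1-en-1-yl}-9-borabicyclo[3.3.1]nonane | I/C(CCC[C@H](C)[C@@H](O[Si](C)(C)C(C)(C)C)CO[Si](C)(C)C(C)(C)C)=C\B1C2CCCC1CCC2 | intermediate (not isolated)
11 | (2R,3S)-1,2-bis[(tert-butyldimethylsilyl)oxy]-7-iodo-3-methyloct-7-ene | C=C(I)CCC[C@H](C)[C@@H](O[Si](C)(C)C(C)(C)C)CO[Si](C)(C)C(C)(C)C | intermediate
12 | (2R,3S)-2-[(tert-butyldimethylsilyl)oxy]-7-iodo-3-methyloct-7-en-1-ol | C=C(I)CCC[C@H](C)[C@@H](O[Si](C)(C)C(C)(C)C)CO | intermediate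
13 | (2R,3S)-2-[(tert-butyldimethylsilyl)oxy]-7-iodo-3-methyloct-7-enal | C=C(I)CCC[C@H](C)[C@@H](O[Si](C)(C)C(C)(C)C)C=O | intermediate
14 | (2R,3S)-2-hydroxy-7-iodo-3-methyloct-7-enal (fragment A) | C=C(I)CCC[C@H](C)[C@@H](O)C=O | intermediate
15 | pent-4-yn-1-ol | C#CCCCO | starting material
16 | 1-methoxy-4-[(pent-4-yn-1-yloxy)methyl]benzene | C#CCCCOCc1ccc(OC)cc1 | intermediate
17 | dimethyl{(1E)-5-[(4-methoxybenzyl)oxy]-2-methylpent-1-en-1-yl}alumane | C[Al](C)/C=C(\C)CCCOCc1ccc(OC)cc1 | intermediate (not isolated)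
18 | (3E)-7-[(4-methoxybenzyl)oxy]-4-methylhept-3-en-1-ol | OCC/C=C(\C)CCCOCc1ccc(OC)cc1 | intermediate
19 | (3E)-7-[(4-methoxybenzyl)oxy]-4-methylhept-3-enal | O=CC/C=C(\C)CCCOCc1ccc(OC)cc1 | intermediate
20 | ethyl propiolate (ethyl prop-2-ynoate) | C#CC(=O)OCC | starting material
21 | ethyl 2-(diisobutylalumanyl)prop-2-enoate | C=C(C(=O)OCC)[Al](CC(C)C)CC(C)C | intermediate (not isolated)
22 | ethyl (5E)-3-hydroxy-9-[(4-methoxybenzyl)oxy]-6-methyl-2-methylidenenon-5-enoate (racemic at C3) | CCOC(=O)C(=C)C(O)C/C=C(\C)CCCOCc1ccc(OC)cc1 | intermediate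
23 | ethyl (2Z,5E)-2-(bromomethyl)-9-[(4-methoxybenzyl)oxy]-6-methylnona-2,5-dienoate (fragment B) | CCOC(=O)/C(CBr)=C/C/C=C(\C)CCCOCc1ccc(OC)cc1 | intermediate
24 | allylindium species from 23 (formulated as the monovalent allylindium) | CCOC(=O)/C(C[In])=C/C/C=C(\C)CCCOCc1ccc(OC)cc1 | intermediate (not isolated)
25 | ethyl (3S,4R,5R,6S)-4,5-dihydroxy-10-iodo-3-{(2E)-6-[(4-methoxybenzyl)oxy]-3-methylhex-2-en-1-yl}-6-methyl-2-methylideneundec-10-enoate | C=C(I)CCC[C@H](C)[C@@H](O)[C@H](O)[C@@H](C/C=C(\C)CCCOCc1ccc(OC)cc1)C(=C)C(=O)OCC | intermediate (not isolated)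
26 | (4S,5R)-5-[(1R,2S)-1-hydroxy-6-iodo-2-methylhept-6-en-1-yl]-4-{(2E)-6-[(4-methoxybenzyl)oxy]-3-methylhex-2-en-1-yl}-3-methylideneoxolan-2-one | C=C(I)CCC[C@H](C)[C@@H](O)[C@@H]1OC(=O)C(=C)[C@@H]1C/C=C(\C)CCCOCc2ccc(OC)cc2 | intermediate
27 | (4S,5R)-5-[(1R,2S)-1-hydroxy-6-iodo-2-methylhept-6-en-1-yl]-4-{[(2R,3R)-3-{3-[(4-methoxybenzyl)oxy]propyl}-3-methyloxiran-2-yl]methyl}-3-methylideneoxolan-2-one | C=C(I)CCC[C@H](C)[C@@H](O)[C@@H]1OC(=O)C(=C)[C@@H]1C[C@H]2O[C@]2(C)CCCOCc3ccc(OC)cc3 | intermediate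
28 | (4S,5R)-5-[(1R,2S)-1-hydroxy-6-iodo-2-methylhept-6-en-1-yl]-4-{[(2R,3R)-3-(3-hydroxypropyl)-3-methyloxiran-2-yl]methyl}-3-methylideneoxolan-2-one | C=C(I)CCC[C@H](C)[C@@H](O)[C@@H]1OC(=O)C(=C)[C@@H]1C[C@H]2O[C@]2(C)CCCO | intermediate
29 | (4S,5R)-5-[(1R,2S)-1-hydroxy-6-iodo-2-methylhept-6-en-1-yl]-3-methylidene-4-{[(2R,3R)-3-methyl-3-(3-oxopropyl)oxiran-2-yl]methyl}oxolan-2-one | C=C(I)CCC[C@H](C)[C@@H](O)[C@@H]1OC(=O)C(=C)[C@@H]1C[C@H]2O[C@]2(C)CCC=O | intermediate
30 | alkenylchromium dichloride of 29 (CrCl2 in place of iodine at C1) | C=C([Cr](Cl)Cl)CCC[C@H](C)[C@@H](O)[C@@H]1OC(=O)C(=C)[C@@H]1C[C@H]2O[C@]2(C)CCC=O | intermediate (not isolated)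
31 | macrocyclic C14 carbinol: 14-membered carbocycle with C1 methylidene, C5 methyl, C6 hydroxyl, 7,8-cis-fused α-methylene-γ-lactone, 10,11-epoxide with C11 methyl, C14 hydroxyl (5S,6R,7R,8S,10R,11R; both C14 epimers) | C=C1CCC[C@H](C)[C@@H](O)[C@@H]2OC(=O)C(=C)[C@@H]2C[C@H]2O[C@]2(C)CCC1O | intermediate
32 | macrocyclic enone: as 31 with C14 ketone (5S,6R,7R,8S,10R,11R) | C=C1CCC[C@H](C)[C@@H](O)[C@@H]2OC(=O)C(=C)[C@@H]2C[C@H]2O[C@]2(C)CCC1=O | intermediate
33 | CNP0124069.2 (5S,6R,7R,8S,10R,11R,14S) | C=C1CCC[C@H](C)[C@@H](O)[C@@H]2OC(=O)C(=C)[C@@H]2C[C@H]2O[C@]2(C)CC[C@@H]1O | target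

**Totals and risks**

Total step count: 22. Longest linear sequence: 17 steps (steps 1–10, then 16–22); the fragment B branch is steps 11–15.

The three steps most likely to fail:

Step 16 (key allylation). The risks are incomplete chelation control at C7, erosion of the syn preference at C8, and loss of the labile α-hydroxy aldehyde 14. The fallback replaces the aqueous indium Barbier reaction by a Keck-type chelation-controlled Lewis-acid allylstannane addition to an α-PMB-oxy aldehyde; it sets out from 11 and 23 and rejoins the route at 28. Bu4NF in THF removes both silyl groups of 11 to give the iodo diol F1. 4-Methoxybenzaldehyde dimethyl acetal with pyridinium p-toluenesulfonate gives the 4-methoxybenzylidene acetal F2. i-Bu2AlH (CH2Cl2, −78 → 0 °C) opens it regioselectively to the secondary PMB ether with free primary alcohol F3. Dess–Martin oxidation gives the α-PMB-oxy aldehyde F4. Separately, 23 with (Bu3Sn)2 and Pd(PPh3)4 (cat.) gives the allylstannane F5. MgBr2·OEt2 (CH2Cl2, −20 °C → rt) chelates the aldehyde and α-alkoxy oxygens of F4 and promotes SE2′ addition of F5 to give the syn,syn hydroxy ester F6. TsOH (cat.) closes it to the bis-PMB lactone F7. Shi epoxidation as in step 17 gives the bis-PMB epoxide F8, and DDQ (3 equiv, pH 7 buffer) removes both PMB groups to give 28.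

Step 17 (Shi epoxidation of 26). The risks are oxidation at the iodoalkene, base-induced loss of the α-methylene lactone, and insufficient facial selectivity on this substrate. The fallback installs the epoxide on fragment B before the fragments are joined; it sets out from 22 and rejoins at 27. Shi epoxidation of 22 under the step 17 conditions (no iodoalkene or lactone present) gives the epoxy Baylis–Hillman alcohol F9 as a mixture of carbinol epimers. N-Bromosuccinimide/Me2S converts it by SN2′ into the epoxy (Z)-bromomethyl enoate F10. Indium-mediated coupling of F10 with 14 in THF/H2O gives the epoxy hydroxy ester F11, which is lactonised without strong acid (2-hydroxypyridine, toluene, 60 °C) to 27.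

Step 20 (Nozaki–Hiyama–Kishi macrocyclisation). The risks are oligomerisation, protodeiodination, and opening of the epoxide by the γ,δ-positioned chromium alkoxide or the Lewis-acidic chromium salts (tetrahydrofuran formation). The fallback closes the ring before the epoxide exists and epoxidises the macrocycle last; it sets out from 26 and rejoins at 33. It still closes the ring by the same chromium chemistry, so it answers the epoxide-related failure modes, not an intrinsic failure of the 14-ring closure. DDQ (pH 7) on 26 gives the diene primary alcohol F12. Copper/nitroxyl aerobic oxidation as in step 19 gives the diene aldehyde F13. CrCl2/NiCl2 at high dilution gives the macrocyclic diene carbinol F14 (C14 epimers). MnO2 gives the macrocyclic diene enone F15. (R)-Me-CBS/catecholborane gives the (14S) 10,11-deoxy compound F16. Shi epoxidation with the D-fructose-derived ketone then attacks the only electron-rich trisubstituted ring alkene to give 33.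

**Further compounds**
F1 | step 16 | (2R,3S)-7-iodo-3-methyloct-7-ene-1,2-diol | C=C(I)CCC[C@H](C)[C@@H](O)CO
F2 | step 16 | (4R)-4-[(2S)-6-iodohept-6-en-2-yl]-2-(4-methoxyphenyl)-1,3-dioxolane (acetal epimers) | C=C(I)CCC[C@H](C)[C@@H]1COC(c2ccc(OC)cc2)O1
F3 | step 16 | (2R,3S)-7-iodo-2-[(4-methoxybenzyl)oxy]-3-methyloct-7-en-1-ol | C=C(I)CCC[C@H](C)[C@@H](OCc1ccc(OC)cc1)CO
F4 | step 16 | (2R,3S)-7-iodo-2-[(4-methoxybenzyl)oxy]-3-methyloct-7-enal | C=C(I)CCC[C@H](C)[C@@H](OCc1ccc(OC)cc1)C=O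
F5 | step 16 | ethyl (2Z,5E)-9-[(4-methoxybenzyl)oxy]-6-methyl-2-[(tributylstannyl)methyl]nona-2,5-dienoate | CCOC(=O)/C(C[Sn](CCCC)(CCCC)CCCC)=C/C/C=C(\C)CCCOCc1ccc(OC)cc1
F6 | step 16 | ethyl (3S,4R,5R,6S)-4-hydroxy-10-iodo-5-[(4-methoxybenzyl)oxy]-3-{(2E)-6-[(4-methoxybenzyl)oxy]-3-methylhex-2-en-1-yl}-6-methyl-2-methylideneundec-10-enoate | C=C(I)CCC[C@H](C)[C@@H](OCc1ccc(OC)cc1)[C@H](O)[C@@H](C/C=C(\C)CCCOCc1ccc(OC)cc1)C(=C)C(=O)OCC
F7 | step 16 | (4S,5R)-5-{(1R,2S)-6-iodo-1-[(4-methoxybenzyl)oxy]-2-methylhept-6-en-1-yl}-4-{(2E)-6-[(4-methoxybenzyl)oxy]-3-methylhex-2-en-1-yl}-3-methylideneoxolan-2-one | C=C(I)CCC[C@H](C)[C@@H](OCc2ccc(OC)cc2)[C@@H]1OC(=O)C(=C)[C@@H]1C/C=C(\C)CCCOCc3ccc(OC)cc3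
F8 | step 16 | (4S,5R)-5-{(1R,2S)-6-iodo-1-[(4-methoxybenzyl)oxy]-2-methylhept-6-en-1-yl}-4-{[(2R,3R)-3-{3-[(4-methoxybenzyl)oxy]propyl}-3-methyloxiran-2-yl]methyl}-3-methylideneoxolan-2-one | C=C(I)CCC[C@H](C)[C@@H](OCc3ccc(OC)cc3)[C@@H]1OC(=O)C(=C)[C@@H]1C[C@H]2O[C@]2(C)CCCOCc4ccc(OC)cc4
F9 | step 17 | ethyl 3-hydroxy-4-[(2R,3R)-3-{3-[(4-methoxybenzyl)oxy]propyl}-3-methyloxiran-2-yl]-2-methylidenebutanoate (C3 epimers) | CCOC(=O)C(=C)C(O)C[C@H]1O[C@]1(C)CCCOCc2ccc(OC)cc2
F10 | step 17 | ethyl (2Z)-2-(bromomethyl)-4-[(2R,3R)-3-{3-[(4-methoxybenzyl)oxy]propyl}-3-methyloxiran-2-yl]but-2-enoate | CCOC(=O)/C(CBr)=C/C[C@H]1O[C@]1(C)CCCOCc2ccc(OC)cc2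
F11 | step 17 | ethyl (3S,4R,5R,6S)-4,5-dihydroxy-10-iodo-3-{[(2R,3R)-3-{3-[(4-methoxybenzyl)oxy]propyl}-3-methyloxiran-2-yl]methyl}-6-methyl-2-methylideneundec-10-enoate | C=C(I)CCC[C@H](C)[C@@H](O)[C@H](O)[C@@H](C[C@H]1O[C@]1(C)CCCOCc2ccc(OC)cc2)C(=C)C(=O)OCC
F12 | step 20 | (4S,5R)-5-[(1R,2S)-1-hydroxy-6-iodo-2-methylhept-6-en-1-yl]-4-[(2E)-6-hydroxy-3-methylhex-2-en-1-yl]-3-methylideneoxolan-2-one | C=C(I)CCC[C@H](C)[C@@H](O)[C@@H]1OC(=O)C(=C)[C@@H]1C/C=C(\C)CCCO
F13 | step 20 | (4E)-6-{(2R,3S)-2-[(1R,2S)-1-hydroxy-6-iodo-2-methylhept-6-en-1-yl]-4-methylidene-5-oxooxolan-3-yl}-4-methylhex-4-enal | C=C(I)CCC[C@H](C)[C@@H](O)[C@@H]1OC(=O)C(=C)[C@@H]1C/C=C(\C)CCC=O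
F14 | step 20 | macrocyclic diene carbinol: as 31 with the (10E)-alkene in place of the epoxide (C14 epimers) | C=C1CCC[C@H](C)[C@@H](O)[C@@H]2OC(=O)C(=C)[C@@H]2C/C=C(\C)CCC1O
F15 | step 20 | macrocyclic diene enone: as 32 with the (10E)-alkene in place of the epoxide | C=C1CCC[C@H](C)[C@@H](O)[C@@H]2OC(=O)C(=C)[C@@H]2C/C=C(\C)CCC1=O
F16 | step 20 | 10,11-deoxy target: (14S)-carbinol with the (10E)-alkene in place of the epoxide | C=C1CCC[C@H](C)[C@@H](O)[C@@H]2OC(=O)C(=C)[C@@H]2C/C=C(\C)CC[C@@H]1O
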